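**Retrosynthetic overview**
1. Prostanoid numbering is used (C1 = ester carbon; ring = C8–C12 with C9 = C=O; C12 carries OAc and the C13–C20 chain). The C12 acetate is installed last from a C12 triethylsilyl ether, after one fragment union (C1–C6 + C7–C20).
2. Key disconnection C7–C6: C7 is the exocyclic carbon β to the C9 ketone (C9(=O)–C8–C7) of the cyclopentenone ring. Fragment A is therefore the cross-conjugated dienone with an exocyclic C7=C8 methylidene next to the ring enone C10=C11–C9=O. Its free CH2 terminus C7 accepts the (E)-C6 alkenyl group of fragment B (an alkenylboronic acid) under rhodium catalysis, and C8 is then set against C12.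
3. Fragment A: the cyclopentene ring comes intact from (R)-4-silyloxycyclopent-2-enone. Anti 1,2-addition of a (Z)-oct-2-enylbarium reagent creates C12, oxidation of the relay carbinol gives the C9 ketone (1,3-carbonyl transposition with chirality transfer), and Mannich methylenation adds C7.
4. Fragment B: acylation of bis(trimethylsilyl)acetylene with methyl succinyl chloride, asymmetric transfer hydrogenation (C4), acetylation, C-desilylation and syn-hydroboration (5E).
5. Ring order: no ring is formed in the route; the only ring of the target is carried through from the starting cyclopentenone.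

Key step: step 13

Remark: the C8 epimer with the C7 chain trans to the C13 chain (cis to the C12 oxygen) is assumed to be the thermodynamically preferred one, since a cis CH2/CH2 contact on the cyclopentenone should cost more than a cis CH2/O contact; C8 is therefore set by equilibration.

**Route**

Step 1
Reactants: 1 (Z)-oct-2-en-1-ol
Product: 2 (Z)-1-chlorooct-2-ene
Conditions: NCS, Me2S, CH2Cl2, −20 → 0 °C
Reagents that add atoms: N-chlorosuccinimide, O=C1CCC(=O)N1Cl
Why: Corey–Kim chlorination, in which chloride displaces the alkoxysulfonium group at the primary carbon by SN2, so neither allylic transposition nor Z to E isomerisation is expected.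

Step 2
Reactants: 2 (Z)-1-chlorooct-2-ene; 3 (R)-4-[(tert-butyldimethylsilyl)oxy]cyclopent-2-en-1-one
Product: 5 (1S,4R)-4-[(tert-butyldimethylsilyl)oxy]-1-[(Z)-oct-2-enyl]cyclopent-2-en-1-ol, via (Z)-oct-2-enylbarium chloride 4 (not isolated)
Conditions: active Ba (BaI2, lithium biphenylide, THF, 23 °C); 2, −78 °C; then 3, −78 °C; aq NH4Cl
Reagents that add atoms: barium metal (generated from barium diiodide BaI2), [Ba] (present only in intermediate 4)
Why: Allylbarium carbonyl allylation, in which the reagent keeps its Z geometry at −78 °C and adds 1,2 through its α-carbon, and it should attack anti to the C4 silyloxy group to set the later C12 centre; the minor diastereomer is removed here by chromatography because after step 4 it would become the enantiomer.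

Step 3
Reactants: 5 (1S,4R)-4-[(tert-butyldimethylsilyl)oxy]-1-[(Z)-oct-2-enyl]cyclopent-2-en-1-ol
Product: 6 (1S,4R)-1-[(Z)-oct-2-enyl]cyclopent-2-ene-1,4-diol
Conditions: n-Bu4NF, THF, 0 → 23 °C
Reagents that add atoms: none
Why: Fluoride-mediated desilylation cleaves the secondary silyl ether and leaves the tertiary allylic alcohol and both alkenes untouched.

Step 4
Reactants: 6 (1S,4R)-1-[(Z)-oct-2-enyl]cyclopent-2-ene-1,4-diol
Product: 7 (S)-4-hydroxy-4-[(Z)-oct-2-enyl]cyclopent-2-en-1-one
Conditions: MnO2, CH2Cl2, 23 °C
Reagents that add atoms: none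
Why: Allylic oxidation with MnO2 touches only the secondary allylic alcohol (the tertiary one cannot be oxidised), which erases the relay stereocentre and completes a 1,3-carbonyl transposition that leaves C12 as the only stereocentre.

Step 5
Reactants: 7 (S)-4-hydroxy-4-[(Z)-oct-2-enyl]cyclopent-2-en-1-one
Product: 8 (S)-4-[(Z)-oct-2-enyl]-4-[(triethylsilyl)oxy]cyclopent-2-en-1-one
Conditions: Et3SiOTf, 2,6-lutidine, CH2Cl2, −78 °C
Reagents that add atoms: triethylsilyl trifluoromethanesulfonate, CC[Si](CC)(CC)OS(=O)(=O)C(F)(F)F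
Why: Silyl triflate silylation is the standard way to cap a hindered tertiary alcohol, and the silyl ether makes the C12 oxygen a non-acidic, poor leaving group for the enolate chemistry that follows.

Step 6
Reactants: 8 (S)-4-[(Z)-oct-2-enyl]-4-[(triethylsilyl)oxy]cyclopent-2-en-1-one
Product: 10 (4R,5RS)-5-[(dimethylamino)methyl]-4-[(Z)-oct-2-enyl]-4-[(triethylsilyl)oxy]cyclopent-2-en-1-one, via lithium dienolate 9 (not isolated)
Conditions: LiN(i-Pr)2, THF, −78 °C; Eschenmoser's salt, −78 → 0 °C
Reagents that add atoms: Eschenmoser's salt (N,N-dimethylmethyleneiminium iodide), C=[N+](C)C.[I-]; lithium diisopropylamide, CC(C)[N-]C(C)C.[Li+] (its lithium is present only in intermediate 9)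
Why: Mannich aminomethylation of a kinetic lithium enolate, regiospecific because C8 is the only enolisable position (C12 is quaternary); the configuration of the new C8 centre is irrelevant since step 7 removes it.

Step 7
Reactants: 10 (4R,5RS)-5-[(dimethylamino)methyl]-4-[(Z)-oct-2-enyl]-4-[(triethylsilyl)oxy]cyclopent-2-en-1-one
Product: 12 (R)-5-methylidene-4-[(Z)-oct-2-enyl]-4-[(triethylsilyl)oxy]cyclopent-2-en-1-one, via ammonium iodide 11 (not isolated)
Conditions: MeI, Et2O, 23 °C; then aq NaHCO3, CH2Cl2, 23 °C
Reagents that add atoms: iodomethane, CI (its atoms are present only in intermediate 11)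
Why: Quaternisation followed by E1cB elimination of trimethylamine from the β-ammonio ketone unveils the exocyclic C7=C8 methylidene under conditions mild enough for the silyl ether and the Z-alkene; 12 is used at once in step 13.

Step 8
Reactants: 13 methyl 4-chloro-4-oxobutanoate; 14 bis(trimethylsilyl)acetylene
Product: 15 methyl 4-oxo-6-(trimethylsilyl)hex-5-ynoate
Conditions: AlCl3, CH2Cl2, 0 °C
Reagents that add atoms: none
Why: Friedel–Crafts-type acylation of the bis-silylalkyne proceeds by ipso-substitution of one silyl group and stops at the mono-ynone, the methyl ester being inert to the acylium ion.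

Step 9
Reactants: 15 methyl 4-oxo-6-(trimethylsilyl)hex-5-ynoate
Product: 16 methyl (4S)-4-hydroxy-6-(trimethylsilyl)hex-5-ynoate
Conditions: Ru[(S,S)-TsNCHPhCHPhNH](p-cymene) (1 mol %), i-PrOH, 23 °C
Reagents that add atoms: none
Why: Noyori asymmetric transfer hydrogenation of an alkynyl ketone, in which the alkynyl group takes the place of the aryl group of the standard model so that the (S,S)-diamine complex should give the (S)-propargylic alcohol, under base-free conditions that spare the ynone and the ester.

Step 10
Reactants: 16 methyl (4S)-4-hydroxy-6-(trimethylsilyl)hex-5-ynoate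
Product: 17 methyl (4S)-4-acetoxy-6-(trimethylsilyl)hex-5-ynoate
Conditions: Ac2O, pyridine, DMAP (cat.), CH2Cl2, 0 °C
Reagents that add atoms: acetic anhydride, CC(=O)OC(C)=O
Why: DMAP-catalysed acylation installs the C4 acetate of the target directly and, done at once, keeps the γ-hydroxy ester from closing to the lactone.

Step 11
Reactants: 17 methyl (4S)-4-acetoxy-6-(trimethylsilyl)hex-5-ynoate
Product: 18 methyl (4S)-4-acetoxyhex-5-ynoate
Conditions: n-Bu4NF, AcOH, THF, 0 °C
Reagents that add atoms: none
Why: Fluoride-induced protodesilylation of the alkynylsilane is fast, and the acetic acid buffer keeps the propargylic acetate and the ester intact.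

Step 12
Reactants: 18 methyl (4S)-4-acetoxyhex-5-ynoate
Product: 20 [(1E,3S)-3-acetoxy-6-methoxy-6-oxohex-1-enyl]boronic acid, via catechol boronate 19 (not isolated)
Conditions: catecholborane, Cy2BH (5 mol %), THF, 23 °C; then H2O, 23 °C
Reagents that add atoms: catecholborane, B1Oc2ccccc2O1 (its boron stays; its catechol unit is present only in intermediate 19); water, O (the two B–OH oxygens)
Why: Dialkylborane-catalysed hydroboration of the terminal alkyne is a syn, anti-Markovnikov addition that fixes the 5E geometry, and hydrolysis of the catechol ester frees the boronic acid without touching the acetate or the ester.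

Step 13
Reactants: 12 (R)-5-methylidene-4-[(Z)-oct-2-enyl]-4-[(triethylsilyl)oxy]cyclopent-2-en-1-one; 20 [(1E,3S)-3-acetoxy-6-methoxy-6-oxohex-1-enyl]boronic acid
Product: 21 methyl (4S,5E)-4-acetoxy-7-[(1R,5R)-5-[(Z)-oct-2-enyl]-2-oxo-5-[(triethylsilyl)oxy]cyclopent-3-enyl]hept-5-enoate
Conditions: 20 (1.5 equiv), [Rh(cod)OH]2 (3 mol %), 1,4-dioxane/H2O 10:1, 30 °C; then DBU (0.2 equiv), CH2Cl2, 0 → 23 °C
Reagents that add atoms: none
Why: Hayashi–Miyaura-type conjugate addition: boron-to-rhodium transmetalation of 20 at the hydroxorhodium (monovalent rhodium) centre gives an (E)-alkenylrhodium with retention of geometry, which carbometalates the exocyclic C7=C8 bond of 12 at the unsubstituted C7 terminus to give an oxa-π-allyl rhodium enolate that water protonates, returning Rh–OH. The closest known reaction type is the rhodium-catalysed 1,4-addition of alkenylboronic acids to enones and α-methylene carbonyl compounds with protonation of the enolate. No ring is closed; the cyclopentenone ring is carried through unchanged. The new stereocentre C8 is α to the C9 ketone and is fixed under thermodynamic control by the resident quaternary C12 centre: brief DBU equilibration should place the C7 chain trans to the larger C13 chain (cis to the silyloxy group), and the silyl ether, unlike an acetate, is a poor leaving group from the dienolate. The step needs chemoselectivity for C7 over the endocyclic acceptor carbon C11, secured because C11 is flanked by the quaternary C12 while C7 is an unhindered CH2, and it needs tolerance of the allylic C4 acetate and the methyl ester, which the neutral aqueous rhodium conditions should provide.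

Step 14
Reactants: 21 methyl (4S,5E)-4-acetoxy-7-[(1R,5R)-5-[(Z)-oct-2-enyl]-2-oxo-5-[(triethylsilyl)oxy]cyclopent-3-enyl]hept-5-enoate
Product: 22 methyl (4S,5E)-4-acetoxy-7-[(1R,5R)-5-hydroxy-5-[(Z)-oct-2-enyl]-2-oxocyclopent-3-enyl]hept-5-enoate
Conditions: HF·pyridine, pyridine, THF, 0 °C
Reagents that add atoms: none
Why: Buffered fluoride cleaves the tertiary triethylsilyl ether without base, so the C4 acetate, the ester and the C8 configuration of the β-hydroxy ketone are preserved.

Step 15
Reactants: 22 methyl (4S,5E)-4-acetoxy-7-[(1R,5R)-5-hydroxy-5-[(Z)-oct-2-enyl]-2-oxocyclopent-3-enyl]hept-5-enoate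
Product: 23 methyl (4S,5E)-4-acetoxy-7-[(1R,5R)-5-acetoxy-5-[(Z)-oct-2-enyl]-2-oxocyclopent-3-enyl]hept-5-enoate (CNP0171642.3)
Conditions: Ac2O, DMAP (0.2 equiv), pyridine, CH2Cl2, 0 → 23 °C
Reagents that add atoms: acetic anhydride, CC(=O)OC(C)=O
Why: DMAP-catalysed acetylation of the tertiary C12 alcohol under weak base and short exposure should avoid E1cB loss of the new β-acetoxy group, and C8 already sits in its preferred configuration.

**Compound list**
1 | (Z)-oct-2-en-1-ol | CCCCC/C=C\CO | starting material
2 | (Z)-1-chlorooct-2-ene | CCCCC/C=C\CCl | intermediate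
3 | (R)-4-[(tert-butyldimethylsilyl)oxy]cyclopent-2-en-1-one | O=C1C=C[C@H](O[Si](C)(C)C(C)(C)C)C1 | starting material
4 | (Z)-oct-2-enylbarium chloride (formed in the flask, not isolated) | CCCCC/C=C\C[Ba]Cl | intermediate
5 | (1S,4R)-4-[(tert-butyldimethylsilyl)oxy]-1-[(Z)-oct-2-enyl]cyclopent-2-en-1-ol | CCCCC/C=C\C[C@@]1(O)C=C[C@H](O[Si](C)(C)C(C)(C)C)C1 | intermediate
6 | (1S,4R)-1-[(Z)-oct-2-enyl]cyclopent-2-ene-1,4-diol | CCCCC/C=C\C[C@@]1(O)C=C[C@H](O)C1 | intermediate
7 | (S)-4-hydroxy-4-[(Z)-oct-2-enyl]cyclopent-2-en-1-one | CCCCC/C=C\C[C@@]1(O)C=CC(=O)C1 | intermediate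
8 | (S)-4-[(Z)-oct-2-enyl]-4-[(triethylsilyl)oxy]cyclopent-2-en-1-one | CCCCC/C=C\C[C@@]1(O[Si](CC)(CC)CC)C=CC(=O)C1 | intermediate
9 | lithium (3R)-3-[(Z)-oct-2-enyl]-3-[(triethylsilyl)oxy]cyclopenta-1,4-dien-1-olate (formed in the flask, not isolated) | CCCCC/C=C\C[C@@]1(O[Si](CC)(CC)CC)C=CC(O[Li])=C1 | intermediate
10 | (4R,5RS)-5-[(dimethylamino)methyl]-4-[(Z)-oct-2-enyl]-4-[(triethylsilyl)oxy]cyclopent-2-en-1-one (C5 epimer mixture, both converge in step 7) | CCCCC/C=C\C[C@@]1(O[Si](CC)(CC)CC)C=CC(=O)C1CN(C)C | intermediate
11 | trimethyl{[(5R)-5-[(Z)-oct-2-enyl]-2-oxo-5-[(triethylsilyl)oxy]cyclopent-3-enyl]methyl}ammonium iodide (formed in the flask, not isolated) | CCCCC/C=C\C[C@@]1(O[Si](CC)(CC)CC)C=CC(=O)C1C[N+](C)(C)C.[I-] | intermediate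
12 | (R)-5-methylidene-4-[(Z)-oct-2-enyl]-4-[(triethylsilyl)oxy]cyclopent-2-en-1-one | CCCCC/C=C\C[C@@]1(O[Si](CC)(CC)CC)C=CC(=O)C1=C | intermediate
13 | methyl 4-chloro-4-oxobutanoate | COC(=O)CCC(Cl)=O | starting material
14 | bis(trimethylsilyl)acetylene | C[Si](C)(C)C#C[Si](C)(C)C | starting material
15 | methyl 4-oxo-6-(trimethylsilyl)hex-5-ynoate | COC(=O)CCC(=O)C#C[Si](C)(C)C | intermediate
16 | methyl (4S)-4-hydroxy-6-(trimethylsilyl)hex-5-ynoate | C[Si](C)(C)C#C[C@H](CCC(=O)OC)O | intermediate
17 | methyl (4S)-4-acetoxy-6-(trimethylsilyl)hex-5-ynoate | C[Si](C)(C)C#C[C@H](CCC(=O)OC)OC(C)=O | intermediate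
18 | methyl (4S)-4-acetoxyhex-5-ynoate | C#C[C@H](CCC(=O)OC)OC(C)=O | intermediate
19 | methyl (4S,5E)-4-acetoxy-6-(1,3,2-benzodioxaborol-2-yl)hex-5-enoate (formed in the flask, not isolated) | B1(/C=C/[C@H](CCC(=O)OC)OC(C)=O)Oc2ccccc2O1 | intermediate
20 | [(1E,3S)-3-acetoxy-6-methoxy-6-oxohex-1-enyl]boronic acid | OB(O)/C=C/[C@H](CCC(=O)OC)OC(C)=O | intermediate
21 | methyl (4S,5E)-4-acetoxy-7-[(1R,5R)-5-[(Z)-oct-2-enyl]-2-oxo-5-[(triethylsilyl)oxy]cyclopent-3-enyl]hept-5-enoate | CCCCC/C=C\C[C@@]1(O[Si](CC)(CC)CC)C=CC(=O)[C@@H]1C/C=C/[C@H](CCC(=O)OC)OC(C)=O | intermediate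
22 | methyl (4S,5E)-4-acetoxy-7-[(1R,5R)-5-hydroxy-5-[(Z)-oct-2-enyl]-2-oxocyclopent-3-enyl]hept-5-enoate | CCCCC/C=C\C[C@@]1(O)C=CC(=O)[C@@H]1C/C=C/[C@H](CCC(=O)OC)OC(C)=O | intermediate
23 | methyl (4S,5E)-4-acetoxy-7-[(1R,5R)-5-acetoxy-5-[(Z)-oct-2-enyl]-2-oxocyclopent-3-enyl]hept-5-enoate, i.e. methyl (4S,5E,8R,12R,14Z)-4,12-diacetoxy-9-oxoprosta-5,10,14-trienoate | CCCCC/C=C\C[C@@]1(OC(C)=O)C=CC(=O)[C@@H]1C/C=C/[C@H](CCC(=O)OC)OC(C)=O | target

**Step count and risks**

Total step count: 15. Longest linear sequence: 10 steps (steps 1–7, then 13–15, from 1); the boronic acid branch (steps 8–12) has 5 steps.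

Steps most likely to fail:

1. Step 13. Boron-to-rhodium transmetalation may be outrun by protodeboronation of 20 and by self-dimerisation of 12. Protonation at C8 may also occur mainly from the face that leads to the 8-epimer, with a DBU equilibrium that lies less far toward 21 than assumed. The fallback changes the nucleophile class and works through a discrete enolate; it sets out from 12 and 18 and bypasses 19 and 20. Hydrozirconation of 18 with Cp2Zr(H)Cl (THF, 23 °C) gives, by the same syn addition that fixes 5E, the alkenylzirconocene chloride F1. F1 adds to 12 under [RhCl(cod)]2 catalysis in anhydrous THF (zirconium-to-rhodium transmetalation, no water and no boron) to give the zirconium dienolate F2. F2 is protonated under kinetic control at −78 °C with AcOH, which is a second handle on C8 independent of equilibration. The fallback comes back to the route at 21.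

2. Step 2. A metallotropic shift of the allylbarium reagent, if the temperature rises above about −70 °C, would erode the Z geometry and lead to γ-attack (branched carbinol); Wurtz-type homocoupling may accompany its formation. The fallback builds the side chain as an alkyne and sets out from 3. Addition of allenylmagnesium bromide (Et2O, −78 °C, SE2' delivery of a propargyl group, anti to the silyloxy group) gives (1S,4R)-4-[(tert-butyldimethylsilyl)oxy]-1-(prop-2-ynyl)cyclopent-2-en-1-ol F3. Double deprotonation (n-BuLi, THF/DMPU) and C-alkylation of the acetylide with 1-iodopentane gives (1S,4R)-4-[(tert-butyldimethylsilyl)oxy]-1-(oct-2-ynyl)cyclopent-2-en-1-ol F4. Semi-hydrogenation (H2, Pd/CaCO3–Pb(OAc)2, quinoline) sets 14Z, and the fallback comes back to the route at 5.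

3. Step 7. The liberated cross-conjugated dienone may condense with itself (Diels–Alder-type dimerisation, polymerisation) during work-up and concentration, and trimethylamine may add back. The fallback is a latent-enone approach in which the dienone is never isolated; it sets out from 10. Quaternisation with MeOTf gives the trimethylammonium triflate F5, a storable salt without iodide that could bind rhodium. F5 is charged as such into the rhodium step with 20, [Rh(cod)OH]2 and KHCO3 in dioxane/H2O, where slow elimination feeds 12 at low stationary concentration to the alkenylrhodium. The fallback comes back to the route at 21.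

**Further compounds**
F1 | step 13 | methyl (4S,5E)-4-acetoxy-6-[chlorobis(cyclopentadienyl)zirconio]hex-5-enoate | Cl[Zr](/C=C/[C@H](CCC(=O)OC)OC(C)=O)(C1C=CC=C1)C1C=CC=C1
F2 | step 13 | chlorobis(cyclopentadienyl)zirconium dienolate of 21 (O-bound at C9, C8=C9 enolate) | CCCCC/C=C\C[C@@]1(O[Si](CC)(CC)CC)C=CC(O[Zr](Cl)(C2C=CC=C2)C2C=CC=C2)=C1C/C=C/[C@H](CCC(=O)OC)OC(C)=O
F3 | step 2 | (1S,4R)-4-[(tert-butyldimethylsilyl)oxy]-1-(prop-2-ynyl)cyclopent-2-en-1-ol | C#CC[C@@]1(O)C=C[C@H](O[Si](C)(C)C(C)(C)C)C1
F4 | step 2 | (1S,4R)-4-[(tert-butyldimethylsilyl)oxy]-1-(oct-2-ynyl)cyclopent-2-en-1-ol | CCCCCC#CC[C@@]1(O)C=C[C@H](O[Si](C)(C)C(C)(C)C)C1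
F5 | step 7 | trimethyl{[(5R)-5-[(Z)-oct-2-enyl]-2-oxo-5-[(triethylsilyl)oxy]cyclopent-3-enyl]methyl}ammonium trifluoromethanesulfonate | CCCCC/C=C\C[C@@]1(O[Si](CC)(CC)CC)C=CC(=O)C1C[N+](C)(C)C.[O-]S(=O)(=O)C(F)(F)F
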